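**Retrosynthetic overview**
- **Feature:** ring A carries the CH2CH2OSO3H chain at C1, H at C2, the catechol oxygens at C3 and C4, Br at C5 and the diarylmethane carbon at C6. The path O–CH2–CH2–C1–C6 lacks only that diarylmethane carbon to be a dihydropyran fused to ring A. The C3 oxygen stands para to C6 and can drive an electrophilic attack there.
- **Endgame:** the sulfate comes from the primary alcohol, sulfated while the four phenols are masked as acetates. The catechols come from methyl ethers, and C5–Br comes from C5–H next to the single free phenol at C4.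
- **Untethering:** the diarylmethane CH2 comes from the benzhydrylic C–O bond of a 1-arylisochroman, cut with Et3SiH and acid.
- **Key disconnection:** an oxa-Pictet–Spengler closure of homovanillyl alcohol and 2,3-dibromo-4,5-dimethoxybenzaldehyde forms the C6–CH and CH–O bonds of the isochroman. The aldehyde comes from vanillin.
- **Ring order:** both benzene rings are bought. The dihydropyran is the only ring made (step 4), and it is opened again in step 5.

Key step: step 4

Assumption: the target is taken as the free hydrogen sulfate as drawn, so the route ends with a cold proton exchange of the sulfate salt.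

**Step 1**
Reactants: 1 vanillin
Product: 2 5-bromovanillin (3-bromo-4-hydroxy-5-methoxybenzaldehyde)
Conditions: Br2 (1.05 equiv), MeOH, 0 °C to rt
Reagents that add atoms: bromine, BrBr
Why: Electrophilic aromatic bromination should go to C5, the only open position ortho or para to the free phenol and also meta to the aldehyde.

**Step 2**
Reactants: 2 5-bromovanillin
Product: 3 5,6-dibromovanillin (2,3-dibromo-4-hydroxy-5-methoxybenzaldehyde)
Conditions: Br2 (1.3 equiv), Fe powder (0.05 equiv), AcOH, 80 °C
Reagents that add atoms: bromine, BrBr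
Why: Lewis-acid-assisted electrophilic aromatic bromination of the now deactivated ring should take the position para to the methoxy group rather than the one wedged between the aldehyde and the methoxy group.

**Step 3**
Reactants: 3 5,6-dibromovanillin
Product: 4 2,3-dibromo-4,5-dimethoxybenzaldehyde
Conditions: MeI (1.5 equiv), K2CO3 (2 equiv), DMF, rt
Reagents that add atoms: iodomethane, CI
Why: Williamson O-methylation of the acidic, bromine-flanked phenoxide with a small electrophile leaves the aldehyde and the aryl bromides untouched.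

**Step 4**
Reactants: 4 2,3-dibromo-4,5-dimethoxybenzaldehyde; 5 homovanillyl alcohol [2-(4-hydroxy-3-methoxyphenyl)ethanol]
Product: 8 (±)-1-(2,3-dibromo-4,5-dimethoxyphenyl)-6-methoxyisochroman-7-ol, via hemiacetal 6 (not isolated), via oxocarbenium ion 7 (not isolated)
Conditions: TfOH (0.2 equiv), acid-washed 4 Å MS, CH2Cl2 (0.05 M), 0 °C to rt
Reagents that add atoms: none
Why: The primary hydroxyl of 5 adds to the protonated aldehyde 4 to give hemiacetal 6, which loses water to the aryl-conjugated oxocarbenium ion 7; C6 of ring A then attacks the cationic carbon and loss of the C6 proton restores the arene, so the C6–CH bond, the CH–O bond and the dihydropyran ring arise in one operation. This is an oxa-Pictet–Spengler cyclisation, established for 3-alkoxy- and 3,4-dialkoxy-2-arylethanols with aromatic aldehydes under Brønsted or Lewis acid catalysis. The ring closes in the 6-endo-trig mode, since both atoms of the C=O+ unit end up inside the new six-membered ring. The new stereocentre at C1 of the isochroman has no controlling element and forms as a racemate, which is harmless because step 5 turns it into a CH2 group. The step needs attack at C6 and not at C2: C6 is para to the C3 methoxy donor and unhindered, C2 is only ortho to it and squeezed between the chain and the methoxy group, and C5, which the free phenol activates, cannot reach the tethered cation while dilution holds back its intermolecular attack. The two bromines raise the electrophilicity of 7, which offsets the shielding by the ortho bromine, and closing the bond while C5 still carries hydrogen keeps the crowding at the future junction low.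

**Step 5**
Reactants: 8 (±)-1-(2,3-dibromo-4,5-dimethoxyphenyl)-6-methoxyisochroman-7-ol
Product: 10 2-[2-(2,3-dibromo-4,5-dimethoxybenzyl)-4-hydroxy-5-methoxyphenyl]ethanol, via benzhydryl cation 9 (not isolated)
Conditions: Et3SiH (5 equiv), TFA, CH2Cl2, 0 °C to rt; then NaHCO3, MeOH–H2O
Reagents that add atoms: none
Why: In this ionic hydrogenation of a benzhydryl ether, protonation of the ring oxygen lets the C1–O bond ionise to cation 9, which the coplanar para methoxy group of ring A stabilises and which hydride transfer from silicon traps irreversibly, so the stereocentre is erased and the alcohol freed, and running it before the bromination leaves the neighbouring C5 position empty so that the cation can flatten against ring A.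

**Step 6**
Reactants: 10 2-[2-(2,3-dibromo-4,5-dimethoxybenzyl)-4-hydroxy-5-methoxyphenyl]ethanol
Product: 11 2-[3-bromo-2-(2,3-dibromo-4,5-dimethoxybenzyl)-4-hydroxy-5-methoxyphenyl]ethanol
Conditions: NBS (1.0 equiv), i-Pr2NH (0.1 equiv), CH2Cl2, 0 °C, dark
Reagents that add atoms: N-bromosuccinimide, O=C1CCC(=O)N1Br
Why: In this amine-catalysed ortho-selective electrophilic bromination of a phenol the free C4 hydroxyl outranks the methoxy groups as director, its para position (C1) and one ortho position (C3) are occupied so that only C5 remains, and ring B is deactivated by its two bromines.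

**Step 7**
Reactants: 11 2-[3-bromo-2-(2,3-dibromo-4,5-dimethoxybenzyl)-4-hydroxy-5-methoxyphenyl]ethanol
Product: 12 3-bromo-4-(2,3-dibromo-4,5-dihydroxybenzyl)-5-(2-hydroxyethyl)benzene-1,2-diol
Conditions: BBr3 (8 equiv), CH2Cl2, −78 to 0 °C; then H2O
Reagents that add atoms: none
Why: Lewis-acid cleavage of aryl methyl ethers (bromide attacks the methyl carbon of each boron-complexed ether) should remove all three methyl groups, while the primary C–O bond is not activated enough for bromide displacement at or below 0 °C and hydrolysis returns the alcohol.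

**Step 8**
Reactants: 12 3-bromo-4-(2,3-dibromo-4,5-dihydroxybenzyl)-5-(2-hydroxyethyl)benzene-1,2-diol
Product: 13 3-bromo-4-(4,5-diacetoxy-2,3-dibromobenzyl)-5-(2-hydroxyethyl)-1,2-phenylene diacetate
Conditions: Ac2O (4.2 equiv), Et3N (4.5 equiv), THF, −20 to 0 °C, Ar
Reagents that add atoms: acetic anhydride, CC(=O)OC(C)=O
Why: In this chemoselective O-acylation the four acidic bromocatechol hydroxyls are ionised by the amine and acylated quickly as phenoxides, whereas the neutral primary alcohol reacts only slowly with the anhydride when no nucleophilic catalyst is present, so the one hydroxyl to be sulfated stays free.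

**Step 9**
Reactants: 13 3-bromo-4-(4,5-diacetoxy-2,3-dibromobenzyl)-5-(2-hydroxyethyl)-1,2-phenylene diacetate
Product: 14 pyridinium 2-[4,5-diacetoxy-3-bromo-2-(4,5-diacetoxy-2,3-dibromobenzyl)phenyl]ethyl sulfate
Conditions: SO3·pyridine (2 equiv), DMF, 0 °C to rt
Reagents that add atoms: sulfur trioxide–pyridine complex, [O-]S(=O)(=O)[n+]1ccccc1
Why: O-sulfation with a sulfur trioxide–amine complex meets a single free hydroxyl, so no selectivity between alcohol and phenols is asked of it, and the neutral conditions leave aryl acetates and aryl bromides alone.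

**Step 10**
Reactants: 14 pyridinium 2-[4,5-diacetoxy-3-bromo-2-(4,5-diacetoxy-2,3-dibromobenzyl)phenyl]ethyl sulfate
Product: 16 2-[3-bromo-2-(2,3-dibromo-4,5-dihydroxybenzyl)-4,5-dihydroxyphenyl]ethyl hydrogen sulfate (CNP0136879.0), via sulfate monoanion 15 (not isolated)
Conditions: NH3 (7 M in MeOH), 0 °C, Ar; then Amberlite IR-120 (H+ form), H2O–MeCN, 0 °C; freeze-drying
Reagents that add atoms: none
Why: Aminolysis of the activated aryl acetates is fast at 0 °C while an alkyl sulfate monoanion resists base, and the cold cation exchange then replaces the ammonium and pyridinium counter-ions by a proton.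

**Compound list**
1 | vanillin | COc1cc(C=O)ccc1O | starting material
2 | 5-bromovanillin | COc1cc(C=O)cc(Br)c1O | intermediate
3 | 5,6-dibromovanillin (2,3-dibromo-4-hydroxy-5-methoxybenzaldehyde) | COc1cc(C=O)c(Br)c(Br)c1O | intermediate
4 | 2,3-dibromo-4,5-dimethoxybenzaldehyde | O=Cc1cc(OC)c(OC)c(Br)c1Br | intermediate
5 | homovanillyl alcohol | COc1cc(CCO)ccc1O | starting material
6 | hemiacetal (racemic, not isolated) | COc1cc(CCOC(O)c2cc(OC)c(OC)c(Br)c2Br)ccc1O | intermediate
7 | oxocarbenium ion (not isolated) | COc1cc(CC[O+]=Cc2cc(OC)c(OC)c(Br)c2Br)ccc1O | intermediate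
8 | (±)-1-(2,3-dibromo-4,5-dimethoxyphenyl)-6-methoxyisochroman-7-ol (racemic) | COc1cc2CCOC(c3cc(OC)c(OC)c(Br)c3Br)c2cc1O | intermediate
9 | benzhydryl cation (not isolated) | OCCc1cc(OC)c(O)cc1[CH+]c1cc(OC)c(OC)c(Br)c1Br | intermediate
10 | 2-[2-(2,3-dibromo-4,5-dimethoxybenzyl)-4-hydroxy-5-methoxyphenyl]ethanol | OCCc1cc(OC)c(O)cc1Cc1cc(OC)c(OC)c(Br)c1Br | intermediate
11 | 2-[3-bromo-2-(2,3-dibromo-4,5-dimethoxybenzyl)-4-hydroxy-5-methoxyphenyl]ethanol | OCCc1cc(OC)c(O)c(Br)c1Cc1cc(OC)c(OC)c(Br)c1Br | intermediate
12 | 3-bromo-4-(2,3-dibromo-4,5-dihydroxybenzyl)-5-(2-hydroxyethyl)benzene-1,2-diol | OCCc1cc(O)c(O)c(Br)c1Cc1cc(O)c(O)c(Br)c1Br | intermediate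
13 | 3-bromo-4-(4,5-diacetoxy-2,3-dibromobenzyl)-5-(2-hydroxyethyl)-1,2-phenylene diacetate | OCCc1cc(OC(C)=O)c(OC(C)=O)c(Br)c1Cc1cc(OC(C)=O)c(OC(C)=O)c(Br)c1Br | intermediate
14 | pyridinium 2-[4,5-diacetoxy-3-bromo-2-(4,5-diacetoxy-2,3-dibromobenzyl)phenyl]ethyl sulfate | c1cc[nH+]cc1.[O-]S(=O)(=O)OCCc1cc(OC(C)=O)c(OC(C)=O)c(Br)c1Cc1cc(OC(C)=O)c(OC(C)=O)c(Br)c1Br | intermediate
15 | sulfate monoanion (ammonium counter-ion, not isolated) | [O-]S(=O)(=O)OCCc1cc(O)c(O)c(Br)c1Cc1cc(O)c(O)c(Br)c1Br | intermediate
16 | 2-[3-bromo-2-(2,3-dibromo-4,5-dihydroxybenzyl)-4,5-dihydroxyphenyl]ethyl hydrogen sulfate | O=S(=O)(O)OCCc1cc(O)c(O)c(Br)c1Cc1cc(O)c(O)c(Br)c1Br | target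

**Total step count:** 10
**Longest linear sequence:** 10 steps (1 to 16); 5 enters at step 4.

**Steps most likely to fail**

**Step 4.**
- **Risk:** the closure may stall before C–C bond formation or be overtaken by intermolecular alkylation. Ring A is pushed only by a methoxy group, and the cationic carbon is shielded by an ortho bromine.
- **Fallback:** it sets out from 4 and 5 and comes back at 10. The junction is made without a tether, by intermolecular Friedel–Crafts benzylation.
- NaBH4 in MeOH reduces 4 to (2,3-dibromo-4,5-dimethoxyphenyl)methanol F1.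
- Ac2O and pyridine convert 5 to 4-(2-acetoxyethyl)-2-methoxyphenyl acetate F2, in which the acylated phenol no longer competes with the methoxy group as director.
- AlCl3 in CH2Cl2 at 0 °C ionises F1 and should benzylate F2 para to the methoxy group. The product is 2-[4-acetoxy-2-(2,3-dibromo-4,5-dimethoxybenzyl)-5-methoxyphenyl]ethyl acetate F3.
- K2CO3 in MeOH then removes both acetyl groups and gives 10.

**Step 8.**
- **Risk:** acyl transfer to the primary hydroxyl, incomplete acylation of the hydroxyls next to bromine, or air oxidation of the catechols in the basic medium may erode the chemoselectivity.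
- **Fallback:** it sets out from 12 and comes back at 15. It uses the opposite acid lability of alkyl and aryl silyl ethers in place of a selective acylation.
- TBSCl and imidazole in DMF silylate all five hydroxyls to the pentakis(tert-butyldimethylsilyl) ether of 12 F4.
- Catalytic camphorsulfonic acid in MeOH–CH2Cl2 at 0 °C cleaves only the primary alkyl silyl ether. This gives 2-[3-bromo-2-(2,3-dibromo-4,5-bis(tert-butyldimethylsilyloxy)benzyl)-4,5-bis(tert-butyldimethylsilyloxy)phenyl]ethanol F5.
- SO3·pyridine in DMF converts F5 to the pyridinium sulfate of the tetrasilyl ether F6.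
- NH4F in MeOH strips the four aryl silyl ethers to monoanion 15, which the same cold proton exchange turns into 16.

**Step 6.**
- **Risk:** site selectivity may be poor, through attack ortho to the methoxy group or on ring B. The doubly benzylic CH2 may also be oxidised, because C5 lies beside the freely rotating dibromobenzyl group.
- **Fallback:** it sets out from 8 and comes back at 11. The bromine is introduced while the two rings are still tied together.
- In 8 the C1 aryl group stands pseudo-axial, so the position ortho to the phenol faces only the C1 hydrogen. There is also neither a diarylmethane CH2 nor a free alcohol.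
- NBS with catalytic i-Pr2NH in CH2Cl2 at 0 °C should give (±)-8-bromo-1-(2,3-dibromo-4,5-dimethoxyphenyl)-6-methoxyisochroman-7-ol F7.
- Et3SiH and TFA in CH2Cl2 then open F7 to 11.

**Further compounds**
F1 | step 4 | (2,3-dibromo-4,5-dimethoxyphenyl)methanol | OCc1cc(OC)c(OC)c(Br)c1Br
F2 | step 4 | 4-(2-acetoxyethyl)-2-methoxyphenyl acetate | COc1cc(CCOC(C)=O)ccc1OC(C)=O
F3 | step 4 | 2-[4-acetoxy-2-(2,3-dibromo-4,5-dimethoxybenzyl)-5-methoxyphenyl]ethyl acetate | CC(=O)OCCc1cc(OC)c(OC(C)=O)cc1Cc1cc(OC)c(OC)c(Br)c1Br
F4 | step 8 | pentakis(tert-butyldimethylsilyl) ether of 12 | CC(C)(C)[Si](C)(C)OCCc1cc(O[Si](C)(C)C(C)(C)C)c(O[Si](C)(C)C(C)(C)C)c(Br)c1Cc1cc(O[Si](C)(C)C(C)(C)C)c(O[Si](C)(C)C(C)(C)C)c(Br)c1Br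
F5 | step 8 | 2-[3-bromo-2-(2,3-dibromo-4,5-bis(tert-butyldimethylsilyloxy)benzyl)-4,5-bis(tert-butyldimethylsilyloxy)phenyl]ethanol | OCCc1cc(O[Si](C)(C)C(C)(C)C)c(O[Si](C)(C)C(C)(C)C)c(Br)c1Cc1cc(O[Si](C)(C)C(C)(C)C)c(O[Si](C)(C)C(C)(C)C)c(Br)c1Br
F6 | step 8 | pyridinium sulfate of the tetrasilyl ether | c1cc[nH+]cc1.[O-]S(=O)(=O)OCCc1cc(O[Si](C)(C)C(C)(C)C)c(O[Si](C)(C)C(C)(C)C)c(Br)c1Cc1cc(O[Si](C)(C)C(C)(C)C)c(O[Si](C)(C)C(C)(C)C)c(Br)c1Br
F7 | step 6 | (±)-8-bromo-1-(2,3-dibromo-4,5-dimethoxyphenyl)-6-methoxyisochroman-7-ol (racemic) | COc1cc2CCOC(c3cc(OC)c(OC)c(Br)c3Br)c2c(Br)c1O
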